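**Retrosynthetic overview**
1. 13 ⇒ 12: the oxirane C–O bonds (C6–O, C7–O) are made last, by a carboxylate-anchored, site- and enantioselective epoxidation of the C6=C7 alkene (proposed new method).
2. 12 ⇒ allylic bromide 8 + tiglic acid 9 (C4–C5 bond, γ-alkylation of a copper dienolate).
3. 8 ⇒ 7 ⇒ ambliofuran 6 (terminal allylic hydroxylation, then bromide).
4. 6 ⇒ farnesyl chloride 4 (from farnesol 3) + 3-furylmethyl Grignard 5 (from 1 via 2) (C16–C17 bond).
5. Rings: the furan is bought intact and the oxirane is the only ring formed, in the final step.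

**Assumptions**
- Chain numbering: C1 = carboxyl carbon, C2(Me)=C3, C6(Me)/C7 = oxirane carbons, C10(Me)=C11, C14(Me)=C15, C17 = CH2 on the furan. The target is (6S,7S).
- Commercial (2E,6E)-farnesol is used as the single geometric isomer.
- Catalyst K (new design, prepared separately, not counted as a step) is the L-fructose-series (ent-Shi) ketone with the 4,5-O-isopropylidene group replaced by a spiro 1,1-dimethylpiperidinium ketal: 1,2-O-isopropylidene-4,5-O-(1,1-dimethylpiperidin-1-ium-4,4-diyl)-β-L-erythro-2,3-hexodiulo-2,6-pyranose triflate, SMILES C1[C@@H]([C@@H](C(=O)[C@@](O1)(COC2(C)C)O2)OC34CC[N+](C)(C)CC4)O3.[O-]S(=O)(=O)C(F)(F)F. It would be made from the L-series ketone 4,5-diol by ketal exchange with 4,4-dimethoxy-1-methylpiperidine and N-methylation with MeOTf.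

**Route**

Step 1
Reactants: 1 furan-3-ylmethanol
Product: 2 3-(chloromethyl)furan
Conditions: SOCl2, pyridine, Et2O, 0 °C
Reagents that add atoms: thionyl chloride, ClS(Cl)=O
Why: Chlorodehydroxylation through the chlorosulfite, with pyridine buffering HCl so the acid-sensitive furan survives and chloride displaces at the primary furylmethyl carbon (SN2).

Step 2
Reactants: 3 (2E,6E)-farnesol
Product: 4 (2E,6E)-farnesyl chloride
Conditions: N-chlorosuccinimide, Me2S, CH2Cl2, −40 → 0 °C
Reagents that add atoms: N-chlorosuccinimide, ClN1C(=O)CCC1=O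
Why: Corey–Kim chlorination converts the primary allylic alcohol to the chloride by SN2 collapse of the alkoxysulfonium salt, without allylic transposition or loss of E geometry.

Step 3
Reactants: 2 3-(chloromethyl)furan; 4 (2E,6E)-farnesyl chloride
Product: 6 ambliofuran (3-[(3E,7E)-4,8,12-trimethyltrideca-3,7,11-trien-1-yl]furan), via 3-furylmethylmagnesium chloride 5 (not isolated)
Conditions: Mg, THF, 0 °C; then 4, Li2CuCl4 (3 mol %), THF, 0 °C
Reagents that add atoms: none
Why: Li2CuCl4-catalysed Grignard cross-coupling (Kochi type) with a primary allylic chloride goes by SN2 substitution at C16 with retention of both E alkenes, because attack at the γ-carbon would build a quaternary centre; no stereocentre is formed.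

Step 4
Reactants: 6 ambliofuran
Product: 7 (2E,6E,10E)-13-(furan-3-yl)-2,6,10-trimethyltrideca-2,6,10-trien-1-ol
Conditions: SeO2 (0.3 equiv), tBuOOH (2.5 equiv), salicylic acid (0.1 equiv), CH2Cl2, 0 °C → rt, to ca. 50 % conversion, 6 recycled
Reagents that add atoms: tert-butyl hydroperoxide, CC(C)(C)OO (terminal oxidant; its oxygen is relayed through catalytic SeO2, O=[Se]=O)
Why: Sharpless SeO2/tBuOOH allylic oxidation (ene reaction, then [2,3]-sigmatropic shift) prefers the E-methyl of the terminal isopropylidene unit, the least hindered trisubstituted alkene, and gives the E-allylic alcohol that fixes the later C6=C7 geometry.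

Step 5
Reactants: 7 (2E,6E,10E)-13-(furan-3-yl)-2,6,10-trimethyltrideca-2,6,10-trien-1-ol
Product: 8 3-[(3E,7E,11E)-13-bromo-4,8,12-trimethyltrideca-3,7,11-trien-1-yl]furan
Conditions: CBr4, PPh3, CH2Cl2, 0 °C; used crude
Reagents that add atoms: carbon tetrabromide, BrC(Br)(Br)Br
Why: The Appel reaction converts the primary allylic alcohol to the bromide under neutral conditions by SN2 displacement of the oxyphosphonium group, so the furan and the alkene geometries are untouched.

Step 6
Reactants: 8 3-[(3E,7E,11E)-13-bromo-4,8,12-trimethyltrideca-3,7,11-trien-1-yl]furan; 9 tiglic acid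
Product: 12 (2E,6E,10E,14E)-17-(furan-3-yl)-2,6,10,14-tetramethylheptadeca-2,6,10,14-tetraenoic acid, via dilithium tiglate dienolate 10 (not isolated), via lithium copper tiglate dienolate 11 (not isolated)
Conditions: 9 (2.5 equiv), LiN(iPr)2 (5 equiv), THF, −78 → 0 °C; CuI (2.5 equiv), −78 °C; then 8, −78 °C → rt; 1 M HCl work-up
Reagents that add atoms: none
Why: γ-Alkylation of a dienolate: the monovalent copper dienolate of tiglic acid (unlike the lithium dienolate, which reacts at the α-carbon) couples at its γ-carbon with the primary allylic bromide by SN2, and re-conjugation gives mainly the 2E (tiglate-type) acid, with α- and 2Z-isomers removed by chromatography.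

Step 7
Reactants: 12 (2E,6E,10E,14E)-17-(furan-3-yl)-2,6,10,14-tetramethylheptadeca-2,6,10,14-tetraenoic acid
Product: 13 (2E)-5-[(2S,3S)-3-[(3E,7E)-10-(furan-3-yl)-4,8-dimethyldeca-3,7-dien-1-yl]-2-methyloxiran-2-yl]-2-methylpent-2-enoic acid (CNP0308047.1)
Conditions: catalyst K (30 mol %), KHSO5 (as 2KHSO5·KHSO4·K2SO4, 1.2 equiv, added over 4 h), K2CO3 (pH ca. 10), Na2EDTA, toluene/H2O, 12 at 0.01 M, 0 °C, stopped at ca. 80 % conversion; NaH2PO4 (pH 5) work-up
Reagents that add atoms: potassium peroxymonosulfate, [K+].[O-]S(=O)(=O)OO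
Why: Proposed new method: an ion-pair-anchored chiral dioxirane epoxidation in which the quaternary ammonium of K pairs with the carboxylate of 12 at the toluene/water interface (the substrate itself is the lipophilic anion that carries the cationic dioxirane out of the water), so the dioxirane oxygen, held about 6–7 Å from the ammonium, is delivered within the ion pair to the nearest electron-rich alkene C6=C7, while C2=C3 is conjugated and electron-poor and C10=C11, C14=C15 and the furan must fold back to reach it and meet no free oxidant in the organic phase; the face is chosen by the spiro transition state of the L-fructose ketone series, which gives (S,S)-epoxides from E-trisubstituted alkenes, so both stereocentres (6S,7S) are set here by syn oxygen transfer; the closest known reaction types are the Shi ketone-catalysed asymmetric epoxidation and phase-transfer epoxidation with ammonium-tagged ketones.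

**Compound list**
1 | furan-3-ylmethanol | OCc1ccoc1 | starting material
2 | 3-(chloromethyl)furan | ClCc1ccoc1 | intermediate
3 | (2E,6E)-farnesol ((2E,6E)-3,7,11-trimethyldodeca-2,6,10-trien-1-ol) | CC(C)=CCC/C(C)=C/CC/C(C)=C/CO | starting material
4 | (2E,6E)-farnesyl chloride ((2E,6E)-1-chloro-3,7,11-trimethyldodeca-2,6,10-triene) | CC(C)=CCC/C(C)=C/CC/C(C)=C/CCl | intermediate
5 | 3-furylmethylmagnesium chloride | Cl[Mg]Cc1ccoc1 | intermediate (not isolated)
6 | ambliofuran (3-[(3E,7E)-4,8,12-trimethyltrideca-3,7,11-trien-1-yl]furan) | CC(C)=CCC/C(C)=C/CC/C(C)=C/CCc1ccoc1 | intermediate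
7 | (2E,6E,10E)-13-(furan-3-yl)-2,6,10-trimethyltrideca-2,6,10-trien-1-ol | OC/C(C)=C/CC/C(C)=C/CC/C(C)=C/CCc1ccoc1 | intermediate
8 | 3-[(3E,7E,11E)-13-bromo-4,8,12-trimethyltrideca-3,7,11-trien-1-yl]furan | BrC/C(C)=C/CC/C(C)=C/CC/C(C)=C/CCc1ccoc1 | intermediate
9 | tiglic acid ((2E)-2-methylbut-2-enoic acid) | C/C=C(\C)C(=O)O | starting material
10 | dilithium tiglate dienolate (dilithium 2-methylbuta-1,3-diene-1,1-diolate) | [Li+].[Li+].[O-]C([O-])=C(C)C=C | intermediate (not isolated)
11 | lithium copper tiglate dienolate (monovalent copper) | [Li+].[Cu+].[O-]C([O-])=C(C)C=C | intermediate (not isolated)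
12 | (2E,6E,10E,14E)-17-(furan-3-yl)-2,6,10,14-tetramethylheptadeca-2,6,10,14-tetraenoic acid | OC(=O)/C(C)=C/CC/C(C)=C/CC/C(C)=C/CC/C(C)=C/CCc1ccoc1 | intermediate
13 | (2E)-5-[(2S,3S)-3-[(3E,7E)-10-(furan-3-yl)-4,8-dimethyldeca-3,7-dien-1-yl]-2-methyloxiran-2-yl]-2-methylpent-2-enoic acid | C/C(=C\CCc1ccoc1)CC/C=C(\C)CC[C@@H]1O[C@@]1(C)CC/C=C(\C)C(=O)O | target

**Step count**
Total: 7 steps (catalyst K not counted). Longest linear sequence: 6 (steps 2–7).

**Three steps most likely to fail**

Step 7 (proposed new method). The risks are incomplete site selectivity (10,11- and 14,15-epoxides, bis-epoxides), oxidation of the furan, and erosion of face selectivity under ion-pair control. The fallback uses known chemistry, sets out from 7 and comes back at 13. Sharpless asymmetric epoxidation of the allylic alcohol 7 (Ti(OiPr)4, L-(+)-diethyl tartrate, tBuOOH, 4 Å sieves, CH2Cl2, −20 °C) touches only the allylic C6=C7 alkene and gives epoxy alcohol F1 with the (2S,3S) configuration. Tf2O and 2,6-lutidine at −78 °C give epoxy triflate F2, which is displaced in the same flask by CH2=CHCH2MgBr (CuBr·SMe2 cat.) to give terminal alkene F3. Cross-metathesis with methyl methacrylate (second-generation Hoveyda–Grubbs catalyst, CH2Cl2, 40 °C) gives methyl ester F4 with the E enoate, and LiOH in THF/H2O gives 13.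

Step 6. The risks are α- instead of γ-alkylation, SN2′ attack on 8 and some 2Z isomer. The fallback sets out from 8 and comes back at 12. Lithiated N-tert-butylethanimine F5 (from the imine and LiN(iPr)2, THF, −78 °C) is alkylated by 8 to give alkylated imine F6, which aqueous oxalic acid hydrolyses on work-up to aldehyde F7. Wittig reaction with ethyl 2-(triphenylphosphoranylidene)propanoate (CH2Cl2, rt) gives ethyl ester F8 with high E selectivity, and LiOH in THF/H2O gives 12.

Step 4. The risks are oxidation at internal allylic positions or at the furan, and low conversion. The fallback moves the oxidation ahead of the furan coupling, sets out from 3 and comes back at 7. Acetylation (Ac2O, pyridine) gives farnesyl acetate F9, and SeO2/tBuOOH oxidation of this furan-free substrate gives hydroxy acetate F10. Li2CuCl4-catalysed substitution of the allylic acetate by excess Grignard 5 (the first equivalent is consumed by the hydroxyl group; THF, −20 °C) gives 7 directly.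

**Further compounds**
F1 | step 7 | [(2S,3S)-3-[(3E,7E)-10-(furan-3-yl)-4,8-dimethyldeca-3,7-dien-1-yl]-2-methyloxiran-2-yl]methanol | C/C(=C\CCc1ccoc1)CC/C=C(\C)CC[C@@H]1O[C@@]1(C)CO
F2 | step 7 | [(2S,3S)-3-[(3E,7E)-10-(furan-3-yl)-4,8-dimethyldeca-3,7-dien-1-yl]-2-methyloxiran-2-yl]methyl trifluoromethanesulfonate | C/C(=C\CCc1ccoc1)CC/C=C(\C)CC[C@@H]1O[C@@]1(C)COS(=O)(=O)C(F)(F)F
F3 | step 7 | 3-[(3E,7E)-10-[(2S,3S)-3-(but-3-en-1-yl)-3-methyloxiran-2-yl]-4,8-dimethyldeca-3,7-dien-1-yl]furan | C/C(=C\CCc1ccoc1)CC/C=C(\C)CC[C@@H]1O[C@@]1(C)CCC=C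
F4 | step 7 | methyl (2E)-5-[(2S,3S)-3-[(3E,7E)-10-(furan-3-yl)-4,8-dimethyldeca-3,7-dien-1-yl]-2-methyloxiran-2-yl]-2-methylpent-2-enoate | C/C(=C\CCc1ccoc1)CC/C=C(\C)CC[C@@H]1O[C@@]1(C)CC/C=C(\C)C(=O)OC
F5 | step 6 | lithiated N-tert-butylethanimine | [Li]CC=NC(C)(C)C
F6 | step 6 | (1E,4E,8E,12E)-N-tert-butyl-15-(furan-3-yl)-4,8,12-trimethylpentadeca-4,8,12-trien-1-imine | CC(C)(C)/N=C/CC/C(C)=C/CC/C(C)=C/CC/C(C)=C/CCc1ccoc1
F7 | step 6 | (4E,8E,12E)-15-(furan-3-yl)-4,8,12-trimethylpentadeca-4,8,12-trienal | O=CCC/C(C)=C/CC/C(C)=C/CC/C(C)=C/CCc1ccoc1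
F8 | step 6 | ethyl (2E,6E,10E,14E)-17-(furan-3-yl)-2,6,10,14-tetramethylheptadeca-2,6,10,14-tetraenoate | CCOC(=O)/C(C)=C/CC/C(C)=C/CC/C(C)=C/CC/C(C)=C/CCc1ccoc1
F9 | step 4 | (2E,6E)-farnesyl acetate | CC(C)=CCC/C(C)=C/CC/C(C)=C/COC(C)=O
F10 | step 4 | (2E,6E,10E)-12-hydroxy-3,7,11-trimethyldodeca-2,6,10-trien-1-yl acetate | OC/C(C)=C/CC/C(C)=C/CC/C(C)=C/COC(C)=O
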